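**Proposed synthesis of (1S,5S)-5-[(12Z)-16-phenylhexadec-12-en-1-yl]cyclohex-2-ene-1,5-diol (15)**

Numbering used throughout: ring C1 (secondary carbinol), C2=C3, C4, C5 (tertiary carbinol), C6; chain C1'–C16'. In systematic numbering 15 is the (1S,3S)-1-substituted cyclohex-4-ene-1,3-diol; the two hydroxyls are cis.

Assumption (remark on the chemistry): the sense of induction of the DACH-phenyl Trost ligand is taken from the palladium-catalysed deracemisation of cyclohex-2-enyl carbonates, where the (R,R)-ligand is taken to give the (S)-configured allylic C–O bond; should bridged carbonate 13 respond in the opposite sense, the (S,S)-ligand is used with nothing else changed.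

## The problem

Target 15 is a cyclohex-2-ene-1,5-diol: C1 is a secondary allylic carbinol, C2=C3 the ring alkene, C4 and C6 methylenes, and C5 a tertiary carbinol carrying a sixteen-carbon chain with a (Z)-C12'=C13' alkene and a terminal phenyl ring. The hard point is C5: both of its ring neighbours are CH2 groups and the two arms first differ one atom further out (C1 carbinol against C3 alkene carbon), so a reagent acting at C5 cannot tell its faces apart directly. C5 must also stand cis-1,3 to C1 with no stereocentre in between to relay the information, and the alkene must end up allylic to C1 and not to C5. The diol is formally the double hydrate of an alkylbenzene, so uncontrolled acid or ionising conditions threaten dehydration and aromatisation. The Z-alkene does not tolerate hydrogenation, radicals or strong electrophiles, and the terminal phenyl ring forbids dissolving-metal steps once it is present. Three features of the ring open a shortcut: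
- When the C1–O bond is ionised, the allyl unit C1–C2–C3 has a mirror plane through C2 and C5 that contains O5 and C1'. C5 then stops being a stereocentre, and both descriptors can be written at once by choosing one allyl terminus.
- O1 and O5 are cis-1,3 and can be bridged by one carbonyl carbon in a 2,4-dioxabicyclo[3.3.1]nonane.
- The six ring carbons with C1' on C5 are those of a mono-alkylbenzene.

## Retrosynthesis

**15 ⇒ 13 (through 14).** In the reverse sense O1 and O5 are tied through a carbonyl carbon, giving the racemic bridged allylic carbonate 13. Forward, zerovalent palladium with a chiral ligand ionises C1–O to the mirror-symmetric π-allyl zwitterion 14, and a new C–O bond is made at one terminus. Setting C5 first and relaying to C1 would ask a reagent to read two nearly identical arms. This cut instead lets a catalyst choose between two allyl CH termini, a problem with a known solution, and moves the only enantioselective event to the last step. The precursor is a racemate made with achiral reagents only. The forward step needs terminus discrimination by the ligand, ionisation of both enantiomers of 13, outer-sphere attack by oxygen and no β-hydride loss.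

**13 ⇒ 12 ⇒ 11 ⇒ 9 (through 10).** The carbonate C–O bond at C1 is cut and H–I is added across C2–C3: allylic carbonate 13 comes from iodocarbonate 12, that from tert-butyl carbonate 11, and that from tertiary homoallylic alcohol 9 through its alkoxide 10. The temporary carbonate decides three things in one closure:
- which alkene carbon receives oxygen (the nearer one, through a six-membered ring);
- on which face (that of O5);
- where the alkene ends up (the E2 step has a single antiperiplanar hydrogen).

Direct allylic oxidation of 9 would face four allylic C–H positions on two faces. Compound 9 has one stereocentre, no 1,3-relationship and an isolated ring alkene. The forward closure must spare C12'=C13'.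

**9 ⇒ 5 + 8 (8 from 7 from 6).** The C12'=C13' bond is cut by a Wittig disconnection into hydroxy aldehyde 5 and ylide 8, made from phosphonium salt 7 and bromide 6. The cut is placed here because the phenyl terminus must arrive after the other arene has been dearomatised, and an unstabilised ylide brings the Z geometry with it. The forward step needs kinetic Z-selectivity next to a free tertiary hydroxyl.

**5 ⇒ 4 ⇒ 3 ⇒ 2 ⇒ 1.** No C–C bond is cut: aldehyde 5 comes from diol 4, that from epoxy acid 3, that from diene acid 2, and that from 12-phenyldodecanoic acid 1. The six ring carbons and twelve chain carbons are bought as one arene, with C5 the ipso carbon. Adding a chain organometallic to a β,γ-unsaturated cyclohexanone would need a ketone that enolises and migrates into conjugation; here no bond is made at the quaternary centre. The forward steps need Birch regiochemistry, peracid selectivity for the only trisubstituted alkene, and hydride attack at the secondary epoxide carbon.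

## Roads not taken

Alternative 1: The most obvious cut is C2=C3 by ring-closing metathesis of diene diol A1 with the second-generation Grubbs catalyst. A1 moves the C5 problem into an acyclic ketone allylation, where allyl and 2-hydroxybut-3-enyl arms must be told apart by 1,3-induction alone. The chain Z-alkene is a third olefin under a catalyst known to isomerise and cross-metathesise. The asymmetric run-up to A1 is also longer than the whole chosen route before its key step.

Alternative 2: The C5–C1' bond is cut from the chiral pool. (−)-Quinic acid A2 already holds the tertiary carbinol; reduction of the carboxyl, excision of the 4,5-diol as the alkene and closure would give spiro-epoxide A3, opened at CH2 by Grignard reagent A4 with catalytic CuI. The carbinol of A2 that is cis to the tertiary hydroxyl and would be kept is R where C1 of 15 is S with the same substituent ranking. The cheap acid therefore maps onto the antipode, and the scarce enantiomer of A2 would be needed. The diol to be excised is trans, several protecting-group steps are unavoidable, and A4 needs its own synthesis with the Z-alkene in place.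

Alternative 3: The C1–H bond is cut: hydroxy-enone A6 is reduced with NaBH4/CeCl3. A6 would come from meso-triol A5 by lipase-catalysed acylation of one enantiotopic secondary hydroxyl, oxidation of the other and β-elimination. The enzyme answers the C5 question, but the cis relationship then rests only on the conformational preference of C5 during the 1,2-reduction. A6 is a β-hydroxy ketone one dehydration away from a phenol tautomer. The chosen plan fixes cis by a covalent bridge and needs no protecting group.

Key step: step 10

## Route

Step 1
Reactants: 1 12-phenyldodecanoic acid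
Product: 2 12-(cyclohexa-1,4-dien-1-yl)dodecanoic acid
Conditions: Li, NH3(l)/THF, t-BuOH, −78 → −33 °C; NH4Cl
Reagents that add atoms: none
Why: Birch reduction; the lithium carboxylate is inert, the alkyl donor ends up on a double bond, and kinetic protonation keeps the diene unconjugated.

Step 2
Reactants: 2 12-(cyclohexa-1,4-dien-1-yl)dodecanoic acid
Product: 3 rac-12-[(1R*,6S*)-7-oxabicyclo[4.1.0]hept-3-en-1-yl]dodecanoic acid
Conditions: mCPBA (1.0 equiv), CH2Cl2, −10 → 0 °C; crude product used at once
Reagents that add atoms: 3-chloroperoxybenzoic acid, OOC(=O)c1cccc(Cl)c1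
Why: Prilezhaev epoxidation; the electrophilic peracid takes the trisubstituted alkene before the disubstituted one, and the two new centres are cis by ring fusion and racemic.

Step 3
Reactants: 3 rac-12-[(1R*,6S*)-7-oxabicyclo[4.1.0]hept-3-en-1-yl]dodecanoic acid
Product: 4 rac-12-(1-hydroxycyclohex-3-en-1-yl)dodecan-1-ol
Conditions: LiAlH4 (excess), THF, 0 → 65 °C; aqueous NaOH work-up
Reagents that add atoms: none
Why: Hydride opens the trisubstituted epoxide by SN2 attack at its secondary carbon, leaving the tertiary alcohol, and reduces the acid to the primary alcohol in the same operation.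

Step 4
Reactants: 4 rac-12-(1-hydroxycyclohex-3-en-1-yl)dodecan-1-ol
Product: 5 rac-12-(1-hydroxycyclohex-3-en-1-yl)dodecanal
Conditions: TEMPO (cat.), PhI(OAc)2, CH2Cl2, 23 °C
Reagents that add atoms: none
Why: Oxoammonium oxidation; only the primary alcohol can be oxidised, it stops at the aldehyde, and the tertiary alcohol and ring alkene are spectators.

Step 5
Reactants: 6 (4-bromobutyl)benzene
Product: 7 triphenyl(4-phenylbutyl)phosphonium bromide
Conditions: PPh3, MeCN, reflux
Reagents that add atoms: triphenylphosphine, c1ccc(cc1)P(c1ccccc1)c1ccccc1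
Why: SN2 quaternisation of a primary bromide.

Step 6
Reactants: 5 rac-12-(1-hydroxycyclohex-3-en-1-yl)dodecanal; 7 triphenyl(4-phenylbutyl)phosphonium bromide
Product: 9 rac-1-[(12Z)-16-phenylhexadec-12-en-1-yl]cyclohex-3-en-1-ol, via triphenyl(4-phenylbutylidene)phosphorane 8 (not isolated)
Conditions: 7 (2.5 equiv), NaN(SiMe3)2 (2.4 equiv), THF, 0 °C; then 5, −78 → 23 °C
Reagents that add atoms: none
Why: Wittig olefination with an unstabilised ylide under lithium-free conditions; the kinetically formed cis-oxaphosphetane gives the Z-alkene. One equivalent of ylide is spent on the tertiary hydroxyl, which returns on work-up.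

Step 7
Reactants: 9 rac-1-[(12Z)-16-phenylhexadec-12-en-1-yl]cyclohex-3-en-1-ol
Product: 11 rac-tert-butyl 1-[(12Z)-16-phenylhexadec-12-en-1-yl]cyclohex-3-en-1-yl carbonate, via lithium alkoxide 10 (not isolated)
Conditions: n-BuLi, THF, −78 → 0 °C; Boc2O, 0 → 23 °C
Reagents that add atoms: di-tert-butyl dicarbonate, CC(C)(C)OC(=O)OC(=O)OC(C)(C)C
Why: O-acylation of the hindered tertiary alcohol as its lithium alkoxide gives the mixed carbonate that carries the carbon of the future bridge.

Step 8
Reactants: 11 rac-tert-butyl 1-[(12Z)-16-phenylhexadec-12-en-1-yl]cyclohex-3-en-1-yl carbonate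
Product: 12 rac-(1S*,5S*,6S*)-6-iodo-1-[(12Z)-16-phenylhexadec-12-en-1-yl]-2,4-dioxabicyclo[3.3.1]nonan-3-one
Conditions: I2 (3 equiv), NaHCO3, MeCN/CH2Cl2, −20 → 0 °C, dark; aqueous Na2S2O3
Reagents that add atoms: iodine, II
Why: Iodocarbonate cyclisation of a homoallylic tert-butyl carbonate: with the carbonate axial, its carbonyl oxygen opens the iodonium ion at the nearer ring carbon in a 6-exo, trans-diaxial closure and the tert-butyl group leaves as 2-methylpropene, so the new C–O bond is cis to C5–O by the geometry of the tether and iodine is axial on the next carbon. Iodonium formation at C12'=C13' is reversible and finds no internal nucleophile, the chemoselectivity on which iodolactonisation of polyunsaturated acids relies.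

Step 9
Reactants: 12 rac-(1S*,5S*,6S*)-6-iodo-1-[(12Z)-16-phenylhexadec-12-en-1-yl]-2,4-dioxabicyclo[3.3.1]nonan-3-one
Product: 13 rac-(1S*,5S*)-1-[(12Z)-16-phenylhexadec-12-en-1-yl]-2,4-dioxabicyclo[3.3.1]non-6-en-3-one
Conditions: DBU, toluene, 80 °C
Reagents that add atoms: none
Why: E2 elimination; the axial iodide has a single antiperiplanar hydrogen, on the methylene away from the carbinol carbon (the carbinol hydrogen is equatorial), so the alkene forms regiospecifically and the carbonate becomes allylic.

Step 10
Reactants: 13 rac-(1S*,5S*)-1-[(12Z)-16-phenylhexadec-12-en-1-yl]-2,4-dioxabicyclo[3.3.1]non-6-en-3-one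
Product: 15 (1S,5S)-5-[(12Z)-16-phenylhexadec-12-en-1-yl]cyclohex-2-ene-1,5-diol, via π-allylpalladium zwitterion 14 (not isolated)
Conditions: Pd2(dba)3·CHCl3 (2.5 mol %), (R,R)-DACH-phenyl Trost ligand, N,N'-[(1R,2R)-cyclohexane-1,2-diyl]bis[2-(diphenylphosphanyl)benzamide] (7.5 mol %), KHCO3, CH2Cl2/H2O, 23 °C
Reagents that add atoms: potassium hydrogencarbonate, [K+].OC([O-])=O (carries the new O1 and is re-formed from hydroxide and CO2); water, O (net source of that oxygen)
Why: The zerovalent palladium–ligand complex binds the ring alkene on the face away from the carbonate bridge and ionises the axial allylic C1–O bond with inversion; both enantiomers of 13 give the same zwitterion 14, whose termini C1 and C3 are exchanged by the mirror plane through C2 and C5, and CO2 is lost from the tethered carbonate. Hydrogencarbonate then attacks one terminus from the face opposite palladium, which is the face of O5, and the allyl hydrogencarbonate loses CO2 to the alcohol, so the net course is retention and the diol can only be cis. The closest known reaction type is the palladium-catalysed deracemisation of cyclohex-2-enyl carbonates by oxygen nucleophiles and the opening of racemic bridged cyclohexenyl lactones through the same mirror-symmetric π-allyl with this ligand class. No ring is closed; the dioxanone ring of the tether is opened. C1 is set by the ligand through the choice of terminus, and C5, which is not stereogenic in 14, takes its descriptor from that same choice, so one C–O bond formation writes both centres. The step needs terminus selectivity (ligand pocket; the C5 substituents lie in the mirror plane and bias neither end), facial selectivity (fixed by anti ionisation and outer-sphere attack) and chemoselectivity (the chain alkene has no allylic leaving group, and the product alcohol does not ionise under these near-neutral conditions, so its configuration is stable). β-Hydride loss from 14 is held back by the low temperature and fast capture by hydrogencarbonate at the water interface.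

## Compound list

1 | 12-phenyldodecanoic acid | OC(=O)CCCCCCCCCCCc1ccccc1 | starting material
2 | 12-(cyclohexa-1,4-dien-1-yl)dodecanoic acid | OC(=O)CCCCCCCCCCCC1=CCC=CC1 | intermediate
3 | rac-12-[(1R*,6S*)-7-oxabicyclo[4.1.0]hept-3-en-1-yl]dodecanoic acid (racemate; one enantiomer drawn) | OC(=O)CCCCCCCCCCC[C@@]12CC=CC[C@@H]1O2 | intermediate
4 | rac-12-(1-hydroxycyclohex-3-en-1-yl)dodecan-1-ol (racemate) | OCCCCCCCCCCCCC1(O)CC=CCC1 | intermediate
5 | rac-12-(1-hydroxycyclohex-3-en-1-yl)dodecanal (racemate) | O=CCCCCCCCCCCCC1(O)CC=CCC1 | intermediate
6 | (4-bromobutyl)benzene | BrCCCCc1ccccc1 | starting material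
7 | triphenyl(4-phenylbutyl)phosphonium bromide | [Br-].c1ccccc1CCCC[P+](c1ccccc1)(c1ccccc1)c1ccccc1 | intermediate
8 | triphenyl(4-phenylbutylidene)phosphorane | c1ccccc1CCCC=P(c1ccccc1)(c1ccccc1)c1ccccc1 | intermediate
9 | rac-1-[(12Z)-16-phenylhexadec-12-en-1-yl]cyclohex-3-en-1-ol (racemate) | OC1(CCCCCCCCCCC/C=C\CCCc2ccccc2)CC=CCC1 | intermediate
10 | lithium alkoxide of 9 (racemate) | [Li+].[O-]C1(CCCCCCCCCCC/C=C\CCCc2ccccc2)CC=CCC1 | intermediate
11 | rac-tert-butyl 1-[(12Z)-16-phenylhexadec-12-en-1-yl]cyclohex-3-en-1-yl carbonate (racemate) | CC(C)(C)OC(=O)OC1(CCCCCCCCCCC/C=C\CCCc2ccccc2)CC=CCC1 | intermediate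
12 | rac-(1S*,5S*,6S*)-6-iodo-1-[(12Z)-16-phenylhexadec-12-en-1-yl]-2,4-dioxabicyclo[3.3.1]nonan-3-one (racemate; one enantiomer drawn) | O=C1O[C@@]2(CCCCCCCCCCC/C=C\CCCc3ccccc3)CC[C@H](I)[C@H](C2)O1 | intermediate
13 | rac-(1S*,5S*)-1-[(12Z)-16-phenylhexadec-12-en-1-yl]-2,4-dioxabicyclo[3.3.1]non-6-en-3-one (racemate; one enantiomer drawn) | O=C1O[C@@]2(CCCCCCCCCCC/C=C\CCCc3ccccc3)CC=C[C@H](C2)O1 | intermediate
14 | mirror-symmetric (η3-cyclohexenyl)palladium carbonate zwitterion of divalent palladium, metal trans to the C5 oxygen (chiral diphosphine on the metal not drawn) | [O-]C(=O)O[C@]1(CCCCCCCCCCC/C=C\CCCc4ccccc4)C[C@@H]2[C@@H]3[C@H](C1)[Pd+]23 | intermediate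
15 | (1S,5S)-5-[(12Z)-16-phenylhexadec-12-en-1-yl]cyclohex-2-ene-1,5-diol | O[C@@H]1C=CC[C@@](O)(CCCCCCCCCCC/C=C\CCCc2ccccc2)C1 | target

## Step count and least certain steps

Total step count: 10. Longest linear sequence: 9 (steps 1–4 and 6–10 from 1); step 5 is a one-step branch. No protecting group is used.

**Step 10 (key step).** The most likely failure is incomplete stereoconvergence. Either the mismatched enantiomer of 13 ionises too slowly, so the process stalls as a kinetic resolution, or the ligand discriminates weakly between the two termini because the axial C5–O substituent sits 1,3 to both. β-Hydride loss from the π-allyl followed by aromatisation is the second risk.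
Fallback: the absolute configuration is set earlier by reagent control and the tether is cleaved without palladium. Setting out from 2, Shi epoxidation with the ketone catalyst of the L-fructose series (KHSO5, K2CO3, Bu4NHSO4, MeCN/dimethoxymethane/aqueous buffer, 0 °C) should give the (1R,6S)-epoxy acid F1. The facial sense is taken from 1-arylcyclohexenes, with the chain in the place of the aryl group. The reagents of steps 3, 4, 6, 7, 8 and 9 then carry the material through (S)-diol F2, (S)-hydroxy aldehyde F3, (S)-alkenol F4, its lithium alkoxide F5, (S)-tert-butyl carbonate F6, (1S,5S,6S)-iodocarbonate F7 and (1S,5S)-allylic carbonate F8. K2CO3 in MeOH at 23 °C cleaves F8 to 15, where the fallback rejoins the route.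

**Step 8.** The most likely failure is loss of chemoselectivity: electrophilic iodine engages the equally electron-rich C12'=C13' alkene (addition, or Z/E isomerisation through iodine atoms). Closure could also be slow because the tertiary carbonate must sit axial.
Fallback: the ring is functionalised before the chain alkene exists. Setting out from 4, double deprotonation (n-BuLi, 2.1 equiv) gives dilithium dialkoxide F9, and Boc2O gives bis(tert-butyl carbonate) F10. IBr (toluene/CH2Cl2, −78 °C) closes the tertiary carbonate to iodocarbonate F11 and leaves the primary carbonate alone. DBU gives allylic carbonate F12, and CF3CO2H in CH2Cl2 at 0 °C removes the acyclic tert-butyl carbonate to give alcohol F13. TEMPO/PhI(OAc)2 gives aldehyde F14, and Wittig reaction with ylide 8 rejoins the route at 13.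

**Step 6.** The most likely failure is erosion of Z-selectivity, because the sodium alkoxide formed from the tertiary hydroxyl changes the aggregation of the ylide and may allow partial equilibration of the oxaphosphetane. The E isomer would be hard to remove.
Fallback: the geometry is fixed by syn hydrogenation of an alkyne. Setting out from 5, Ohira–Bestmann homologation (dimethyl (1-diazo-2-oxopropyl)phosphonate, K2CO3, MeOH) gives terminal alkyne F15. n-BuLi (2.1 equiv, THF/DMPU) gives dilithio derivative F16, which 1-bromo-3-phenylpropane alkylates on carbon to internal alkyne F17. Semi-hydrogenation (H2, Pd/CaCO3 poisoned with Pb(OAc)2, quinoline), stopped at one equivalent so the ring alkene is spared, rejoins the route at 9.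

## Further compounds

F1 | step 10 | 12-[(1R,6S)-7-oxabicyclo[4.1.0]hept-3-en-1-yl]dodecanoic acid | OC(=O)CCCCCCCCCCC[C@@]12CC=CC[C@@H]1O2
F2 | step 10 | 12-[(1S)-1-hydroxycyclohex-3-en-1-yl]dodecan-1-ol | OCCCCCCCCCCCC[C@@]1(O)CC=CCC1
F3 | step 10 | 12-[(1S)-1-hydroxycyclohex-3-en-1-yl]dodecanal | O=CCCCCCCCCCCC[C@@]1(O)CC=CCC1
F4 | step 10 | (1S)-1-[(12Z)-16-phenylhexadec-12-en-1-yl]cyclohex-3-en-1-ol | O[C@]1(CCCCCCCCCCC/C=C\CCCc2ccccc2)CC=CCC1
F5 | step 10 | lithium (1S)-1-[(12Z)-16-phenylhexadec-12-en-1-yl]cyclohex-3-en-1-olate | [Li+].[O-][C@]1(CCCCCCCCCCC/C=C\CCCc2ccccc2)CC=CCC1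
F6 | step 10 | tert-butyl (1S)-1-[(12Z)-16-phenylhexadec-12-en-1-yl]cyclohex-3-en-1-yl carbonate | CC(C)(C)OC(=O)O[C@]1(CCCCCCCCCCC/C=C\CCCc2ccccc2)CC=CCC1
F7 | step 10 | (1S,5S,6S)-6-iodo-1-[(12Z)-16-phenylhexadec-12-en-1-yl]-2,4-dioxabicyclo[3.3.1]nonan-3-one | O=C1O[C@@]2(CCCCCCCCCCC/C=C\CCCc3ccccc3)CC[C@H](I)[C@H](C2)O1
F8 | step 10 | (1S,5S)-1-[(12Z)-16-phenylhexadec-12-en-1-yl]-2,4-dioxabicyclo[3.3.1]non-6-en-3-one | O=C1O[C@@]2(CCCCCCCCCCC/C=C\CCCc3ccccc3)CC=C[C@H](C2)O1
F9 | step 8 | dilithium dialkoxide of 4 (racemate) | [Li+].[Li+].[O-]CCCCCCCCCCCCC1([O-])CC=CCC1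
F10 | step 8 | rac-tert-butyl 12-{1-[(tert-butoxycarbonyl)oxy]cyclohex-3-en-1-yl}dodecyl carbonate | CC(C)(C)OC(=O)OCCCCCCCCCCCCC1(OC(=O)OC(C)(C)C)CC=CCC1
F11 | step 8 | rac-tert-butyl 12-[(1S*,5S*,6S*)-6-iodo-3-oxo-2,4-dioxabicyclo[3.3.1]nonan-1-yl]dodecyl carbonate (one enantiomer drawn) | CC(C)(C)OC(=O)OCCCCCCCCCCCC[C@@]12CC[C@H](I)[C@H](C2)OC(=O)O1
F12 | step 8 | rac-tert-butyl 12-[(1S*,5S*)-3-oxo-2,4-dioxabicyclo[3.3.1]non-6-en-1-yl]dodecyl carbonate (one enantiomer drawn) | CC(C)(C)OC(=O)OCCCCCCCCCCCC[C@@]12CC=C[C@H](C2)OC(=O)O1
F13 | step 8 | rac-(1S*,5S*)-1-(12-hydroxydodecyl)-2,4-dioxabicyclo[3.3.1]non-6-en-3-one (one enantiomer drawn) | OCCCCCCCCCCCC[C@@]12CC=C[C@H](C2)OC(=O)O1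
F14 | step 8 | rac-12-[(1S*,5S*)-3-oxo-2,4-dioxabicyclo[3.3.1]non-6-en-1-yl]dodecanal (one enantiomer drawn) | O=CCCCCCCCCCCC[C@@]12CC=C[C@H](C2)OC(=O)O1
F15 | step 6 | rac-1-(tridec-12-yn-1-yl)cyclohex-3-en-1-ol | C#CCCCCCCCCCCCC1(O)CC=CCC1
F16 | step 6 | dilithium acetylide alkoxide of F15 (racemate) | [Li+].[Li+].[C-]#CCCCCCCCCCCCC1([O-])CC=CCC1
F17 | step 6 | rac-1-(16-phenylhexadec-12-yn-1-yl)cyclohex-3-en-1-ol | OC1(CCCCCCCCCCCC#CCCCc2ccccc2)CC=CCC1
A1 | alternative 1 | (3S,5S)-5-[(12Z)-16-phenylhexadec-12-en-1-yl]octa-1,7-diene-3,5-diol | C=C[C@@H](O)C[C@](O)(CCCCCCCCCCC/C=C\CCCc1ccccc1)CC=C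
A2 | alternative 2 | (−)-quinic acid, (1S,3R,4S,5R)-1,3,4,5-tetrahydroxycyclohexane-1-carboxylic acid | C1[C@H]([C@H]([C@@H](C[C@@]1(C(=O)O)O)O)O)O
A3 | alternative 2 | (3S,5S)-1-oxaspiro[2.5]oct-6-en-5-ol | O[C@@H]1C=CC[C@@]2(CO2)C1
A4 | alternative 2 | [(11Z)-15-phenylpentadec-11-en-1-yl]magnesium bromide | Br[Mg]CCCCCCCCCC/C=C\CCCc1ccccc1
A5 | alternative 3 | all-cis-1-[(12Z)-16-phenylhexadec-12-en-1-yl]cyclohexane-1,3,5-triol (meso) | O[C@H]1C[C@@H](O)C[C@](O)(CCCCCCCCCCC/C=C\CCCc2ccccc2)C1
A6 | alternative 3 | (5S)-5-hydroxy-5-[(12Z)-16-phenylhexadec-12-en-1-yl]cyclohex-2-en-1-one | O=C1C=CC[C@@](O)(CCCCCCCCCCC/C=C\CCCc2ccccc2)C1
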